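**Convention and assumptions (one line):** atom labels C1–C15 follow daucane numbering of the target (C1 = quaternary ring-fusion carbon, C4 = isopropyl carbinol, C5 = ring-fusion CH, C6 = ester carbon, C8/C9 = epoxide carbons); piperitone is used as the racemate because its stereocentre is erased in step 3; for each chiral catalyst or auxiliary the enantiomer that gives the drawn configuration is meant.

## Retrosynthetic overview

1. Target ⇐ α-face epoxidation of the C8=C9 alkene and acylation of the C6 hydroxyl of the syn-1,3-diol 14.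
2. 14 ⇐ chelation-controlled reduction of hydroazulenone 13; the seven-membered ring ⇐ ring-closing metathesis of methallyl ketone 12.
3. 12 ⇐ acyl transfer from the bicyclic β-lactone 9.
4. Key step: 9 ⇐ acyclic keto acid 7 by catalytic aldol-lactonisation, which closes the cyclopentane (C4–C5) and the β-lactone (C4–O) together and sets C4 and C5.
5. 7 ⇐ oxidative ring cleavage of cyclohexanone 5 ⇐ asymmetric conjugate addition to piperitone (sets C1). Ring order: cyclopentane + β-lactone (step 4), β-lactone opened (step 5), cycloheptene (step 6), oxirane (step 9).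

## Route

Step 1
Reactants: 1 piperitone; 2 but-3-en-1-ylmagnesium bromide
Product: 4 (3S)-3-(but-3-en-1-yl)-3-methyl-6-(propan-2-yl)cyclohexan-1-one, via magnesium enolate 3 (not isolated)
Conditions: 2 (1.3 equiv), Cu(OTf)2 (3 mol %), chiral imidazolinium NHC precursor (4 mol %), Et2O, 0 °C; aq. NH4Cl
Reagents that add atoms: none
Why: Copper-catalysed asymmetric conjugate addition of a Grignard reagent to a β-methyl cyclohexenone builds the all-carbon quaternary centre C1, the chiral copper–carbene complex choosing the enone face regardless of the remote centre that is erased later.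

Step 2
Reactants: 4 (3S)-3-(but-3-en-1-yl)-3-methyl-6-(propan-2-yl)cyclohexan-1-one
Product: 5 (3R)-3-[(2E)-but-2-en-1-yl]-3-methyl-6-(propan-2-yl)cyclohexan-1-one
Conditions: RuHCl(CO)(PPh3)3 (2 mol %), toluene, 80 °C
Reagents that add atoms: none
Why: Ruthenium-hydride alkene isomerisation (hydrometalation/β-hydride elimination) moves the terminal alkene one position and stalls there because the next position is neopentylic; no stereocentre is touched (the descriptor change is only a CIP priority change, and E/Z is irrelevant because the geometry is lost in step 6).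

Step 3
Reactants: 5 (3R)-3-[(2E)-but-2-en-1-yl]-3-methyl-6-(propan-2-yl)cyclohexan-1-one
Product: 7 (3R)-3-[(2E)-but-2-en-1-yl]-3,7-dimethyl-6-oxooctanoic acid, via α-hydroperoxy ketone 6 (not isolated)
Conditions: KOt-Bu (3 equiv), O2 (1 atm), t-BuOH/THF, 0 °C; aq. HCl
Reagents that add atoms: dioxygen O=O
Why: Base-mediated aerobic cleavage of an α-branched ketone: the thermodynamic enolate (towards the isopropyl-bearing carbon, away from the quaternary centre) traps O2 and the α-hydroperoxide fragments through a dioxetane to isopropyl ketone plus carboxylate, leaving C1 untouched.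

Step 4
Reactants: 7 (3R)-3-[(2E)-but-2-en-1-yl]-3,7-dimethyl-6-oxooctanoic acid
Product: 9 (1R,2R,5R)-2-[(2E)-but-2-en-1-yl]-2-methyl-5-(propan-2-yl)-6-oxabicyclo[3.2.0]heptan-7-one, via tosyl mixed anhydride 8 (not isolated)
Conditions: TsCl (1.25 equiv), i-Pr2NEt (4 equiv), LiCl (1 equiv), HBTM (20 mol %), CH2Cl2, 23 °C
Reagents that add atoms: none
Why: Nucleophile-catalysed intramolecular aldol-lactonisation: the acylammonium enolate adds 5-exo to the isopropyl ketone and the tertiary alkoxide closes the β-lactone, so both rings form together with an obligatory cis fusion (C4–O syn to C5–C6), and the chiral isothiourea, reinforced by the lactone preferring the face of the smaller C1 methyl, sets C4 and C5 as drawn.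

Step 5
Reactants: 9 (1R,2R,5R)-2-[(2E)-but-2-en-1-yl]-2-methyl-5-(propan-2-yl)-6-oxabicyclo[3.2.0]heptan-7-one; 10 (2-methylprop-2-en-1-yl)magnesium chloride
Product: 12 1-[(1R,2R,5R)-5-[(2E)-but-2-en-1-yl]-2-hydroxy-5-methyl-2-(propan-2-yl)cyclopentyl]-3-methylbut-3-en-1-one, via Weinreb amide 11 (not isolated)
Conditions: MeONHMe·HCl (1.5 equiv), i-PrMgCl (3.2 equiv), THF, −20 °C; then 10 (3 equiv), −20 to 0 °C; cold aq. NH4Cl
Reagents that add atoms: none
Why: Aminolysis of the strained β-lactone gives the β-hydroxy Weinreb amide, whose chelated tetrahedral intermediate stops the allylic Grignard at the ketone (Weinreb ketone synthesis); no stereocentre is formed and the cold, non-equilibrating conditions preserve C5.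

Step 6
Reactants: 12 1-[(1R,2R,5R)-5-[(2E)-but-2-en-1-yl]-2-hydroxy-5-methyl-2-(propan-2-yl)cyclopentyl]-3-methylbut-3-en-1-one
Product: 13 (3R,3aR,8aR)-3-hydroxy-6,8a-dimethyl-3-(propan-2-yl)-2,3,3a,5,8,8a-hexahydroazulen-4(1H)-one
Conditions: second-generation Hoveyda–Grubbs catalyst (5 mol %), toluene (5 mM), 80 °C
Reagents that add atoms: none
Why: Ring-closing metathesis between the methallyl and butenyl alkenes closes the seven-membered ring with loss of propene and places the trisubstituted alkene unambiguously at C8=C9; the trans ring fusion is inherited from C1 and C5.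

Step 7
Reactants: 13 (3R,3aR,8aR)-3-hydroxy-6,8a-dimethyl-3-(propan-2-yl)-2,3,3a,5,8,8a-hexahydroazulen-4(1H)-one
Product: 14 (3R,3aS,4R,8aR)-6,8a-dimethyl-3-(propan-2-yl)-1,2,3,3a,4,5,8,8a-octahydroazulene-3,4-diol
Conditions: Et2BOMe (1.2 equiv), NaBH4, THF/MeOH 4:1, −78 °C; AcOH, MeOH co-evaporation
Reagents that add atoms: none
Why: Narasaka–Prasad reduction: the C4 hydroxyl and C6 ketone form a six-membered boron chelate and external hydride attacks the face opposite C1, giving the 1,3-syn diol, i.e. the C6 alcohol cis to the C4 hydroxyl.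

Step 8
Reactants: 14 (3R,3aS,4R,8aR)-6,8a-dimethyl-3-(propan-2-yl)-1,2,3,3a,4,5,8,8a-octahydroazulene-3,4-diol; 15 4-(acetyloxy)benzoic acid
Product: 17 (3R,3aS,4R,8aR)-3-hydroxy-6,8a-dimethyl-3-(propan-2-yl)-1,2,3,3a,4,5,8,8a-octahydroazulen-4-yl 4-hydroxybenzoate, via aryl acetate ester 16 (not isolated)
Conditions: 15, EDC·HCl, DMAP, CH2Cl2, rt; then pyrrolidine, 0 °C
Reagents that add atoms: none
Why: Steglich esterification acylates only the secondary C6 hydroxyl with retention (the tertiary C4 hydroxyl is inert), and pyrrolidine then removes the far more electrophilic aryl acetate by aminolysis without touching the hindered benzoate.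

Step 9
Reactants: 17 (3R,3aS,4R,8aR)-3-hydroxy-6,8a-dimethyl-3-(propan-2-yl)-1,2,3,3a,4,5,8,8a-octahydroazulen-4-yl 4-hydroxybenzoate
Product: 18 target CNP0163817.3
Conditions: mCPBA, NaHCO3, CH2Cl2, 0 °C
Reagents that add atoms: 3-chloroperoxybenzoic acid OOC(=O)c1cccc(Cl)c1
Why: Prilezhaev epoxidation: the face of the alkene bearing the angular C1 methyl and the C6 aroyloxy group is screened, so the peracid adds from the opposite face and gives the C8/C9 configuration of the target.

## Compound list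

1 | piperitone, 3-methyl-6-(propan-2-yl)cyclohex-2-en-1-one (racemic) | CC1=CC(=O)C(C(C)C)CC1 | starting material
2 | but-3-en-1-ylmagnesium bromide (THF solution) | C=CCC[Mg]Br | starting material
3 | bromo{[(3S)-3-(but-3-en-1-yl)-3-methyl-6-(propan-2-yl)cyclohex-1-en-1-yl]oxy}magnesium | CC(C)C1CC[C@](C)(CCC=C)C=C1O[Mg]Br | intermediate
4 | (3S)-3-(but-3-en-1-yl)-3-methyl-6-(propan-2-yl)cyclohexan-1-one (C6 epimers) | CC(C)C1CC[C@](C)(CCC=C)CC1=O | intermediate
5 | (3R)-3-[(2E)-but-2-en-1-yl]-3-methyl-6-(propan-2-yl)cyclohexan-1-one (C6 epimers) | CC(C)C1CC[C@](C)(C/C=C/C)CC1=O | intermediate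
6 | (5R)-5-[(2E)-but-2-en-1-yl]-2-hydroperoxy-5-methyl-2-(propan-2-yl)cyclohexan-1-one | CC(C)C1(OO)CC[C@](C)(C/C=C/C)CC1=O | intermediate
7 | (3R)-3-[(2E)-but-2-en-1-yl]-3,7-dimethyl-6-oxooctanoic acid | CC(C)C(=O)CC[C@](C)(C/C=C/C)CC(=O)O | intermediate
8 | (3R)-3-[(2E)-but-2-en-1-yl]-3,7-dimethyl-6-oxooctanoic 4-methylbenzenesulfonic anhydride | CC(C)C(=O)CC[C@](C)(C/C=C/C)CC(=O)OS(=O)(=O)c1ccc(C)cc1 | intermediate
9 | (1R,2R,5R)-2-[(2E)-but-2-en-1-yl]-2-methyl-5-(propan-2-yl)-6-oxabicyclo[3.2.0]heptan-7-one | CC(C)[C@]12CC[C@](C)(C/C=C/C)[C@H]1C(=O)O2 | intermediate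
10 | (2-methylprop-2-en-1-yl)magnesium chloride (THF solution) | CC(=C)C[Mg]Cl | starting material
11 | (1R,2R,5R)-5-[(2E)-but-2-en-1-yl]-2-hydroxy-N-methoxy-N,5-dimethyl-2-(propan-2-yl)cyclopentane-1-carboxamide | CC(C)[C@]1(O)CC[C@](C)(C/C=C/C)[C@H]1C(=O)N(C)OC | intermediate
12 | 1-[(1R,2R,5R)-5-[(2E)-but-2-en-1-yl]-2-hydroxy-5-methyl-2-(propan-2-yl)cyclopentyl]-3-methylbut-3-en-1-one | CC(C)[C@]1(O)CC[C@](C)(C/C=C/C)[C@H]1C(=O)CC(C)=C | intermediate
13 | (3R,3aR,8aR)-3-hydroxy-6,8a-dimethyl-3-(propan-2-yl)-2,3,3a,5,8,8a-hexahydroazulen-4(1H)-one | CC(C)[C@]1(O)CC[C@]2(C)CC=C(C)CC(=O)[C@H]21 | intermediate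
14 | (3R,3aS,4R,8aR)-6,8a-dimethyl-3-(propan-2-yl)-1,2,3,3a,4,5,8,8a-octahydroazulene-3,4-diol | CC(C)[C@]1(O)CC[C@]2(C)CC=C(C)C[C@@H](O)[C@H]21 | intermediate
15 | 4-(acetyloxy)benzoic acid | CC(=O)Oc1ccc(cc1)C(O)=O | starting material
16 | (3R,3aS,4R,8aR)-3-hydroxy-6,8a-dimethyl-3-(propan-2-yl)-1,2,3,3a,4,5,8,8a-octahydroazulen-4-yl 4-(acetyloxy)benzoate | CC(C)[C@]1(O)CC[C@]2(C)CC=C(C)C[C@@H](OC(=O)c3ccc(OC(C)=O)cc3)[C@H]21 | intermediate
17 | (3R,3aS,4R,8aR)-3-hydroxy-6,8a-dimethyl-3-(propan-2-yl)-1,2,3,3a,4,5,8,8a-octahydroazulen-4-yl 4-hydroxybenzoate | CC(C)[C@]1(O)CC[C@]2(C)CC=C(C)C[C@@H](OC(=O)c3ccc(O)cc3)[C@H]21 | intermediate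
18 | CNP0163817.3, (1R,4R,5S,6R,8R,9S)-8,9-epoxy-4-hydroxydaucan-6-yl 4-hydroxybenzoate (daucane numbering) | CC(C)[C@]1(O)CC[C@]2(C)C[C@@H]3O[C@]3(C)C[C@@H](OC(=O)c3ccc(O)cc3)[C@H]21 | target

## Step count and risks

Total steps: 9. Longest linear sequence: 9 (from piperitone 1).

Three steps most likely to fail, each with a fallback:

**Step 4 (aldol-lactonisation onto a hindered isopropyl ketone next to a quaternary carbon; facial control).** The fallback sets out from 7 and replaces catalyst control by an auxiliary. Acylation of (4S)-4-benzyl-1,3-oxazolidin-2-one through the pivaloyl mixed anhydride (PivCl, Et3N, LiCl) gives the N-acyl oxazolidinone F3. Soft enolisation (TiCl4, i-Pr2NEt, CH2Cl2, −78 to 0 °C) triggers an intramolecular titanium-enolate aldol onto the ketone to give the aldol imide F4. Transamination with Me3Al/MeONHMe·HCl delivers the Weinreb amide 11, where the route is rejoined before the Grignard addition of step 5.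

**Step 3 (aerobic cleavage: regiochemistry of enolisation, over-oxidation of the product ketone).** The fallback sets out from 5 and separates oxygenation from cleavage. Thermodynamic silylation (TMSCl, Et3N, DMF, 110 °C) gives the tetrasubstituted trimethylsilyl enol ether F1. MeLi liberates the lithium enolate, which is hydroxylated with Davis oxaziridine to the α-hydroxy ketone F2. Glycol-type cleavage with NaIO4 in aqueous THF returns the keto acid 7.

**Step 5 (one-pot lactone aminolysis and allylic Grignard addition: over-addition, conjugation of the β,γ-unsaturated ketone).** The fallback sets out from 9 and goes through the aldehyde oxidation level. i-Bu2AlH at −78 °C reduces the β-lactone to the hydroxy aldehyde F5. Addition of 10 gives the homoallylic alcohol F6 as a carbinol epimer mixture. Dess–Martin periodinane oxidises only the secondary alcohol and returns ketone 12.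

## Further compounds

F1 | step 3 | trimethyl{[(5R)-5-[(2E)-but-2-en-1-yl]-5-methyl-2-(propan-2-yl)cyclohex-1-en-1-yl]oxy}silane | CC(C)C1=C(O[Si](C)(C)C)C[C@@](C)(C/C=C/C)CC1
F2 | step 3 | (5R)-5-[(2E)-but-2-en-1-yl]-2-hydroxy-5-methyl-2-(propan-2-yl)cyclohexan-1-one | CC(C)C1(O)CC[C@](C)(C/C=C/C)CC1=O
F3 | step 4 | (4S)-4-benzyl-3-[(3R)-3-[(2E)-but-2-en-1-yl]-3,7-dimethyl-6-oxooctanoyl]-1,3-oxazolidin-2-one | CC(C)C(=O)CC[C@](C)(C/C=C/C)CC(=O)N1[C@@H](Cc2ccccc2)COC1=O
F4 | step 4 | (4S)-4-benzyl-3-{[(1R,2R,5R)-5-[(2E)-but-2-en-1-yl]-2-hydroxy-5-methyl-2-(propan-2-yl)cyclopentyl]carbonyl}-1,3-oxazolidin-2-one | CC(C)[C@]1(O)CC[C@](C)(C/C=C/C)[C@H]1C(=O)N1[C@@H](Cc2ccccc2)COC1=O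
F5 | step 5 | (1R,2R,5R)-5-[(2E)-but-2-en-1-yl]-2-hydroxy-5-methyl-2-(propan-2-yl)cyclopentane-1-carbaldehyde | CC(C)[C@]1(O)CC[C@](C)(C/C=C/C)[C@H]1C=O
F6 | step 5 | 1-[(1S,2R,5R)-5-[(2E)-but-2-en-1-yl]-2-hydroxy-5-methyl-2-(propan-2-yl)cyclopentyl]-3-methylbut-3-en-1-ol (carbinol epimers) | CC(C)[C@]1(O)CC[C@](C)(C/C=C/C)[C@H]1C(O)CC(C)=C
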